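**Retrosynthetic overview** (side chain numbered C1'–C11' outward from C3 of the isochromanone)

1. Target 16 ⇐ 15 by one hydrogenation (C4'=C5' saturated, both benzyl ethers removed); 15 ⇐ hydroxy amide 14 by lactonisation (O2–C1 bond).
2. 14 ⇐ C2-symmetric diepoxide 5 by two SN2 openings of its terminal oxiranes: aryl–C4 bond from aryl metal 12, C10'–C11' bond from MeMgBr.
3. 5 ⇐ two molecules of (R)-epoxy-alkene 4 by self-metathesis, which forms C4'=C5'; 4 ⇐ (R)-epichlorohydrin 1 + butenyl Grignard 2; amide 10 ⇐ bromide 6 in three steps.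
4. Enabling feature: the carbinol carbons C3 (lactone ring) and C9' (side chain) each lie four CH2 groups from the C4'–C5' bond and have the same spatial sense (3R and 9'S differ only through CIP ranking), so C4–C10' is a hidden C2-symmetric 1,10-dioxygenated C12 unit with that bond at its midpoint.
5. Ring order: the benzene ring is purchased; the δ-lactone ring (C1, O2, C3, C4, C4a, C8a) is the only ring formed, in step 8.

Key step: step 2

Remark: 2 (commercial THF solution) and 6 are taken as purchasable; the alkene in 5 and 13–15 is an E/Z mixture, left open in the SMILES because step 9 hydrogenates it.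

**Route**

Step 1
Reactants: 1 (R)-epichlorohydrin; 2 but-3-en-1-ylmagnesium bromide
Product: 4 (R)-2-(pent-4-en-1-yl)oxirane, via (R)-1-chlorohept-6-en-2-ol 3 (not isolated)
Conditions: CuI (5 mol %), THF, −40 → −10 °C; then aq NaOH (50 %), rt
Reagents that add atoms: none
Why: Copper-catalysed Grignard opening of the epoxide at its CH2 carbon (SN2, C–Cl spared) followed by Williamson closure of the chlorohydrin onto CH2Cl should transpose the oxirane without touching the stereocentre, so (R)-1 gives (R)-4.

Step 2
Reactants: 4 (R)-2-(pent-4-en-1-yl)oxirane (two molecules)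
Product: 5 (2R,2'R)-2,2'-(oct-4-ene-1,8-diyl)bis(oxirane) as an E/Z mixture
Conditions: Grubbs II (1 mol %), 1,4-benzoquinone (10 mol %), CH2Cl2 (0.5 M), 40 °C, Ar sweep
Reagents that add atoms: none
Why: The Ru alkylidene engages the terminal alkene of 4 in [2+2] cycloaddition/cycloreversion through ruthenacyclobutanes (Chauvin mechanism), and loss of ethylene drives two molecules of 4 to the internal alkene 5. The closest known reaction type is the self-metathesis (homodimerisation) of functionalised terminal alkenes with second-generation Grubbs catalysts, which tolerate epoxides. No ring is closed and no stereocentre is created: both oxygen-bearing stereocentres of the target come from (R)-4, and because C3 and C9' have the same spatial sense the R,R-dimer carries both at once, while statistical pairing should turn a small ee deficit of 4 mainly into the minor meso-type diastereomer and not into the enantiomer. The step needs chemoselectivity for the C=C bond over the two oxiranes and no cross-selectivity at all, since both partners are the same Type-I alkene with the epoxide three CH2 groups away; benzoquinone is added to suppress Ru–H-mediated double-bond migration. The E/Z ratio is irrelevant because step 9 hydrogenates the alkene.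

Step 3
Reactants: 6 1,3-bis(benzyloxy)-5-bromobenzene
Product: 7 2,4-bis(benzyloxy)-6-bromobenzaldehyde
Conditions: POCl3, DMF, 0 → 70 °C; then ice–water
Reagents that add atoms: N,N-dimethylformamide CN(C)C=O; water O
Why: In this Vilsmeier–Haack formylation the chloroiminium ion should attack the resorcinol diether ring ortho to bromine and para to one benzyloxy group, the position between the two benzyloxy groups being the more hindered.

Step 4
Reactants: 7 2,4-bis(benzyloxy)-6-bromobenzaldehyde
Product: 8 2,4-bis(benzyloxy)-6-bromobenzoic acid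
Conditions: NaClO2, NaH2PO4, 2-methyl-2-butene, t-BuOH–THF–H2O, rt
Reagents that add atoms: sodium chlorite [Na+].[O-]Cl=O
Why: Pinnick oxidation converts the hindered aryl aldehyde into the acid under buffered conditions, and the alkene scavenger removes HOCl so that the electron-rich ring should not be chlorinated.

Step 5
Reactants: 8 2,4-bis(benzyloxy)-6-bromobenzoic acid
Product: 10 N,N-diethyl-2,4-bis(benzyloxy)-6-bromobenzamide, via acid chloride 9 (not isolated)
Conditions: (COCl)2, DMF (cat.), CH2Cl2, 0 °C → rt; then Et2NH (3 equiv), CH2Cl2, 0 °C → rt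
Reagents that add atoms: diethylamine CCNCC
Why: Acid chloride formation and aminolysis is the standard entry to a 2,6-disubstituted tertiary benzamide, which shields the carboxyl carbon against the organometallics of steps 6 and 7.

Step 6
Reactants: 10 N,N-diethyl-2,4-bis(benzyloxy)-6-bromobenzamide; 5 (2R,2'R)-2,2'-(oct-4-ene-1,8-diyl)bis(oxirane) (3 equiv, excess recovered)
Product: 13 N,N-diethyl-2,4-bis(benzyloxy)-6-[(2R)-2-hydroxy-10-[(2R)-oxiran-2-yl]dec-6-en-1-yl]benzamide, via aryllithium 11 (not isolated), via arylmagnesium bromide 12 (not isolated)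
Conditions: n-BuLi, THF, −78 °C; MgBr2 (THF), −78 → −40 °C; CuI (10 mol %), 5, −40 → 0 °C; aq NH4Cl
Reagents that add atoms: none
Why: Bromine–lithium exchange, transmetalation to magnesium and copper-catalysed SN2 opening of one of the two homotopic terminal epoxides at its CH2 carbon should forge the aryl–C4 bond without touching either stereocentre, the excess of C2-symmetric 5 holding double opening down and the hindered amide staying inert.

Step 7
Reactants: 13 N,N-diethyl-2,4-bis(benzyloxy)-6-[(2R)-2-hydroxy-10-[(2R)-oxiran-2-yl]dec-6-en-1-yl]benzamide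
Product: 14 N,N-diethyl-2,4-bis(benzyloxy)-6-[(2R,11S)-2,11-dihydroxytridec-6-en-1-yl]benzamide
Conditions: MeMgBr (4 equiv), CuI (20 mol %), THF, −40 → −10 °C; aq NH4Cl
Reagents that add atoms: methylmagnesium bromide C[Mg]Br
Why: Copper-catalysed SN2 opening of the remaining terminal epoxide by the methyl Grignard reagent turns the oxirane CH2 into the ethyl group and unveils the (S)-carbinol with its configuration untouched, the first equivalent only deprotonating the free hydroxyl.

Step 8
Reactants: 14 N,N-diethyl-2,4-bis(benzyloxy)-6-[(2R,11S)-2,11-dihydroxytridec-6-en-1-yl]benzamide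
Product: 15 (3R)-6,8-bis(benzyloxy)-3-[(9S)-9-hydroxyundec-4-en-1-yl]-3,4-dihydro-1H-isochromen-1-one
Conditions: TsOH·H2O (1.2 equiv), toluene, 90 °C
Reagents that add atoms: none
Why: Acid-promoted intramolecular alcoholysis of the ortho-(2-hydroxyalkyl)benzamide closes the six-membered lactone by attack of the C3 hydroxyl on the carboxamide carbon with loss of diethylamine, with retention at C3 because its C–O bond is not broken and with no comparably favoured ring available to the remote C9' hydroxyl.

Step 9
Reactants: 15 (3R)-6,8-bis(benzyloxy)-3-[(9S)-9-hydroxyundec-4-en-1-yl]-3,4-dihydro-1H-isochromen-1-one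
Product: 16 (3R)-6,8-dihydroxy-3-[(9S)-9-hydroxyundecyl]-3,4-dihydro-1H-isochromen-1-one (CNP0340379.1)
Conditions: H2 (1 atm), 10 % Pd/C, EtOAc–EtOH, rt
Reagents that add atoms: none
Why: Heterogeneous hydrogenation should saturate the disubstituted alkene and hydrogenolyse both benzyl ethers in one operation, leaving the lactone, the homobenzylic C3–O bond and both stereocentres untouched.

**Compound list**

1 | (R)-epichlorohydrin | ClC[C@H]1CO1 | starting material
2 | but-3-en-1-ylmagnesium bromide | C=CCC[Mg]Br | starting material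
3 | (R)-1-chlorohept-6-en-2-ol (present as its magnesium alkoxide) | C=CCCC[C@@H](O)CCl | intermediate (not isolated)
4 | (R)-2-(pent-4-en-1-yl)oxirane | C=CCCC[C@@H]1CO1 | intermediate
5 | (2R,2'R)-2,2'-(oct-4-ene-1,8-diyl)bis(oxirane), E/Z mixture | C1O[C@@H]1CCCC=CCCC[C@@H]1CO1 | intermediate
6 | 1,3-bis(benzyloxy)-5-bromobenzene | Brc1cc(OCc2ccccc2)cc(OCc2ccccc2)c1 | starting material
7 | 2,4-bis(benzyloxy)-6-bromobenzaldehyde | O=Cc1c(Br)cc(OCc2ccccc2)cc1OCc1ccccc1 | intermediate
8 | 2,4-bis(benzyloxy)-6-bromobenzoic acid | OC(=O)c1c(Br)cc(OCc2ccccc2)cc1OCc1ccccc1 | intermediate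
9 | 2,4-bis(benzyloxy)-6-bromobenzoyl chloride | ClC(=O)c1c(Br)cc(OCc2ccccc2)cc1OCc1ccccc1 | intermediate (not isolated)
10 | N,N-diethyl-2,4-bis(benzyloxy)-6-bromobenzamide | CCN(CC)C(=O)c1c(Br)cc(OCc2ccccc2)cc1OCc1ccccc1 | intermediate
11 | [3,5-bis(benzyloxy)-2-(diethylcarbamoyl)phenyl]lithium | CCN(CC)C(=O)c1c([Li])cc(OCc2ccccc2)cc1OCc1ccccc1 | intermediate (not isolated)
12 | [3,5-bis(benzyloxy)-2-(diethylcarbamoyl)phenyl]magnesium bromide | CCN(CC)C(=O)c1c([Mg]Br)cc(OCc2ccccc2)cc1OCc1ccccc1 | intermediate (not isolated)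
13 | N,N-diethyl-2,4-bis(benzyloxy)-6-[(2R)-2-hydroxy-10-[(2R)-oxiran-2-yl]dec-6-en-1-yl]benzamide | CCN(CC)C(=O)c1c(C[C@H](O)CCCC=CCCC[C@@H]2CO2)cc(OCc2ccccc2)cc1OCc1ccccc1 | intermediate
14 | N,N-diethyl-2,4-bis(benzyloxy)-6-[(2R,11S)-2,11-dihydroxytridec-6-en-1-yl]benzamide | CCN(CC)C(=O)c1c(C[C@H](O)CCCC=CCCC[C@@H](O)CC)cc(OCc2ccccc2)cc1OCc1ccccc1 | intermediate
15 | (3R)-6,8-bis(benzyloxy)-3-[(9S)-9-hydroxyundec-4-en-1-yl]-3,4-dihydro-1H-isochromen-1-one | CC[C@H](O)CCCC=CCCC[C@@H]1Cc2cc(OCc3ccccc3)cc(OCc3ccccc3)c2C(=O)O1 | intermediate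
16 | (3R)-6,8-dihydroxy-3-[(9S)-9-hydroxyundecyl]-3,4-dihydro-1H-isochromen-1-one | CC[C@H](O)CCCCCCCC[C@@H]1Cc2cc(O)cc(O)c2C(=O)O1 | target

**Count**

Total steps: 9. Longest linear sequence: 7 (steps 3, 4, 5, 6, 7, 8, 9).

**Steps most likely to fail, with fallbacks**

Step 6. The chelated, hindered ortho-carboxamido aryl metal may open the epoxide sluggishly, so that self-condensation of the aryl metal or double opening of the diepoxide competes. The fallback sets out from 6 and 5 and returns at 15; it uses a simple, more reactive aryl Grignard reagent and installs the lactone carbonyl afterwards. Magnesium insertion into 6 should give 3,5-bis(benzyloxy)phenylmagnesium bromide F1. CuI-catalysed opening of 5 (3 equiv) would give (2R)-1-[3,5-bis(benzyloxy)phenyl]-10-[(2R)-oxiran-2-yl]dec-6-en-2-ol F2. MeMgBr/CuI would then give (2R,11S)-1-[3,5-bis(benzyloxy)phenyl]tridec-6-ene-2,11-diol F3. NBS (1.0 equiv, CH2Cl2, −40 °C) should brominate the ring ortho to the alkyl chain to give (2R,11S)-1-[3,5-bis(benzyloxy)-2-bromophenyl]tridec-6-ene-2,11-diol F4. Palladium-catalysed carbonylative lactonisation (CO 1 atm, Pd(OAc)2/Xantphos, Et3N, toluene, 100 °C) would close the lactone to 15.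

Step 2. Ru-hydride-mediated double-bond migration could give chain-shortened dimers, or the oxiranes could deactivate the catalyst and stall conversion. The fallback sets out from 4 (with 12 from step 6) and returns at 15; it opens the epoxide of each half first and forms the same C4'=C5' bond by cross-metathesis between two epoxide-free halves. MeMgBr/CuI on 4 should give (S)-oct-7-en-3-ol F5. Opening of 4 with 12 under CuI catalysis would give N,N-diethyl-2,4-bis(benzyloxy)-6-[(2R)-2-hydroxyhept-6-en-1-yl]benzamide F6. TsOH in toluene would lactonise it to (3R)-6,8-bis(benzyloxy)-3-(pent-4-en-1-yl)-3,4-dihydro-1H-isochromen-1-one F7. Cross-metathesis of F7 with an excess of F5 (Hoveyda–Grubbs II, CH2Cl2, 40 °C) would deliver 15.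

Step 8. The di-ortho-substituted tertiary amide may resist intramolecular alcoholysis, and forcing acid could add a hydroxyl to the alkene or dehydrate the C9' carbinol. The fallback sets out from 8 and 5 and returns at 15; it replaces the amide by an ester and reverses the order of the two epoxide openings, so that the lactone closes spontaneously in the aryl addition. MeI/K2CO3 on 8 should give methyl 2,4-bis(benzyloxy)-6-bromobenzoate F8. MeMgBr/CuI on an excess of 5 would give (3S)-11-[(2R)-oxiran-2-yl]undec-7-en-3-ol F9. Bromine–magnesium exchange of F8 with i-PrMgCl·LiCl (THF, −20 °C) would give methyl 2,4-bis(benzyloxy)-6-(chloromagnesio)benzoate F10. CuI-catalysed opening of F9 (as its magnesium alkoxide) by F10 generates the C3 alkoxide next to the ester, which should close directly to 15.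

**Further compounds**

F1 | step 6 | 3,5-bis(benzyloxy)phenylmagnesium bromide | Br[Mg]c1cc(OCc2ccccc2)cc(OCc2ccccc2)c1
F2 | step 6 | (2R)-1-[3,5-bis(benzyloxy)phenyl]-10-[(2R)-oxiran-2-yl]dec-6-en-2-ol | C1O[C@@H]1CCCC=CCCC[C@@H](O)Cc1cc(OCc2ccccc2)cc(OCc2ccccc2)c1
F3 | step 6 | (2R,11S)-1-[3,5-bis(benzyloxy)phenyl]tridec-6-ene-2,11-diol | CC[C@H](O)CCCC=CCCC[C@@H](O)Cc1cc(OCc2ccccc2)cc(OCc2ccccc2)c1
F4 | step 6 | (2R,11S)-1-[3,5-bis(benzyloxy)-2-bromophenyl]tridec-6-ene-2,11-diol | CC[C@H](O)CCCC=CCCC[C@@H](O)Cc1cc(OCc2ccccc2)cc(OCc2ccccc2)c1Br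
F5 | step 2 | (S)-oct-7-en-3-ol | CC[C@H](O)CCCC=C
F6 | step 2 | N,N-diethyl-2,4-bis(benzyloxy)-6-[(2R)-2-hydroxyhept-6-en-1-yl]benzamide | CCN(CC)C(=O)c1c(C[C@H](O)CCCC=C)cc(OCc2ccccc2)cc1OCc1ccccc1
F7 | step 2 | (3R)-6,8-bis(benzyloxy)-3-(pent-4-en-1-yl)-3,4-dihydro-1H-isochromen-1-one | C=CCCC[C@@H]1Cc2cc(OCc3ccccc3)cc(OCc3ccccc3)c2C(=O)O1
F8 | step 8 | methyl 2,4-bis(benzyloxy)-6-bromobenzoate | COC(=O)c1c(Br)cc(OCc2ccccc2)cc1OCc1ccccc1
F9 | step 8 | (3S)-11-[(2R)-oxiran-2-yl]undec-7-en-3-ol | CC[C@H](O)CCCC=CCCC[C@@H]1CO1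
F10 | step 8 | methyl 2,4-bis(benzyloxy)-6-(chloromagnesio)benzoate | COC(=O)c1c([Mg]Cl)cc(OCc2ccccc2)cc1OCc1ccccc1
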